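(Its constants were chosen freely; the flask was simulated.)

Count amounts first: substrate and coupling partner reversibly form intermediate, intermediate goes on to product, and product crystallises above its solubility.

substrate 0.17 M; coupling partner 1.80 equiv; time 12 min

- amount of product and crystals together at 12 min, in percent of the substrate charged
- concentration of product in solution at 3.0 min, in percent of saturation
- the change that raises the amount of product and crystals together at 12 min, in percent of the substrate charged most ("none" if none brings more than 2 percentage points) (blue / violet / red / none)
- amount of product and crystals together at 12 min, in percent of the substrate charged, after blue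

- blue: doubling the dissolution coefficient of step 2, all else as stated
- violet: doubling the solubility in step 2, all else as stated
- red: doubling the amount of coupling partner, all else as stated

How much product must this flask make before a solid can appear? Divide the solubility 0.071 M by the substrate charged 0.17 M. That gives 41.8% of the charge, and I call this percentage the crystal threshold.

Can the flask reach it in 12 min? Grant it every molecule of substrate as intermediate from the start. With 4.9 × 10⁻⁴ s⁻¹, product then reaches 29.7%, less than the threshold. So no crystals form, blue has no solid to act on, and violet raises a threshold that is not reached.

How much product, then? Solve both ends and join them, holding c(coupling partner) at its charge 0.306 M, which makes step 3 pseudo-first-order. At the start, intermediate rises; late, it stands at a plateau of 55.6% of the charge. It approaches this at 0.172 min⁻¹, forward and back together. Integrating this curve and multiplying by 4.9 × 10⁻⁴ s⁻¹ gives my 11.3% at 12 min, also for blue. At 3.0 min it gives 1.07%, which is 2.56% of saturation. Read these as high: the reckoning holds c(coupling partner) at its charge and lets step 1 take nothing away from the intermediate curve. Red, reckoned alike, gives 17.7%, a gain of 6.4 percentage points, more than 2 points, so I choose red.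

The forecast gives 9.1% (8.5% to 9.8%), less than my figure, with 2.4% of saturation, red as best, and 9.1% after blue, on the ground that “no crystals appear”.

The simulation gives 9.15%, 2.39% of saturation, red as best with a gain of 5.6 points, and 9.15% after blue.

    intermediate → product (k1 = 4.9 × 10⁻⁴ s⁻¹)
    crystals ⇌ product, rate k2*(cs2 - [product]) while solid is left; crystals form when [product] > cs2 (cs2 = 0.071 M, k2 = 0.28 s⁻¹)
    substrate + coupling partner ⇌ intermediate (K3 = 4.1 M⁻¹, k3 = 0.0052 M⁻¹ s⁻¹)

In the flask at 3.24 min, intermediate falls back 2.6 times faster than it goes on, and at 12.0 min it holds 35.5% of the charge. Product and crystals together stand at 9.15%, less than the threshold 41.8%, with crystals at 0%. The flask with 0.43 M of substrate has a threshold of 16.5%, and its product at 12.0 min stands at 15.5%, less than that, with crystals at 0%.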